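**Retrosynthetic overview**

- Larreantin is a 2-methoxy-1,4-naphthoquinone (ring A quinone, ring B benzenoid). It is traced back through O-debenzylation, (NH4)2Ce(NO3)6 oxidation of a 1,2,4-trimethoxynaphthalene, and deoxygenation of a C6 aroyl group to the C6 benzyl group.
- The plan rests on ring B and its contiguous edge C5(H)–C6(benzyl)–C7(Me)–C8(aryl). Cutting C5–C6 and C7–C8 gives a 2-(arylmethyl)-3,4,6-trimethoxybenzaldehyde (CHO carbon = C5, diarylmethane carbon = C8, ring A as the trimethoxyarene) and an aryl but-2-ynone (C6, C7). These are joined by light-driven enolisation, [4+2] cycloaddition and loss of water.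
- The aldehyde comes from the benzylic alcohol, the 2-benzylbenzoic acid and a 3-arylphthalide, which is made by amide-directed ortho-lithiation of N,N-diethyl-2,4,5-trimethoxybenzamide and addition to O-benzylvanillin.
- The ynone comes from O-benzylvanillin and 1-propynylmagnesium bromide, then MnO2.
- Ring order: ring A is bought as the arene, ring B is closed in the key step, and ring A is turned into the quinone near the end.

Key step: step 8

Assumption: the target SMILES has no stereodescriptor, so the C8–aryl axis is treated as configurationally undefined. All chiral intermediates are racemic and their stereocentres are erased before the target. Positions are numbered as in the target naphthoquinone from compound 15 onward.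

**Route**

Step 1
Reactants: 1 2,4,5-trimethoxybenzoic acid
Product: 3 N,N-diethyl-2,4,5-trimethoxybenzamide, via acid chloride 2 (not isolated)
Conditions: (COCl)2, DMF (cat.), CH2Cl2, 0 °C → rt; concentrate; Et2NH, Et3N, CH2Cl2, 0 °C → rt
Reagents that add atoms: diethylamine, CCNCC
Why: Acyl chloride formation followed by amidation is a standard amide synthesis, and the aryl methyl ethers are inert to it.

Step 2
Reactants: 3 N,N-diethyl-2,4,5-trimethoxybenzamide; 4 4-benzyloxy-3-methoxybenzaldehyde
Product: 7 3-(4-benzyloxy-3-methoxyphenyl)-4,5,7-trimethoxyisobenzofuran-1(3H)-one (racemic phthalide), via aryllithium 5 (not isolated), via hydroxy amide 6 (not isolated)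
Conditions: s-BuLi, TMEDA, THF, −78 °C; 4, −78 °C → rt; aq HCl; then TsOH·H2O, PhMe, reflux
Reagents that add atoms: none
Why: Directed ortho-metalation places lithium at the only free position ortho to the tertiary amide (also acidified by the neighbouring OMe), the aryllithium adds 1,2 to the aldehyde, and acid-promoted lactonisation expels Et2NH; the new carbinol centre is racemic and is removed in step 3.

Step 3
Reactants: 7 3-(4-benzyloxy-3-methoxyphenyl)-4,5,7-trimethoxyisobenzofuran-1(3H)-one
Product: 8 2-(4-benzyloxy-3-methoxybenzyl)-3,4,6-trimethoxybenzoic acid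
Conditions: Zn dust (activated by CuSO4), 10% aq KOH, pyridine, reflux; then aq HCl
Reagents that add atoms: none
Why: Zinc–alkali reductive cleavage of the doubly benzylic C–O bond of 3-arylphthalides is an established route to 2-benzylbenzoic acids and, unlike catalytic hydrogenolysis, should leave the aryl benzyl ether intact.

Step 4
Reactants: 8 2-(4-benzyloxy-3-methoxybenzyl)-3,4,6-trimethoxybenzoic acid
Product: 9 [2-(4-benzyloxy-3-methoxybenzyl)-3,4,6-trimethoxyphenyl]methanol
Conditions: LiAlH4, THF, 0 °C → reflux; aq NaOH work-up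
Reagents that add atoms: none
Why: Hydride reduction of a carboxylic acid to the primary alcohol with LiAlH4 tolerates the di-ortho substitution at reflux and does not touch the ethers.

Step 5
Reactants: 9 [2-(4-benzyloxy-3-methoxybenzyl)-3,4,6-trimethoxyphenyl]methanol
Product: 10 2-(4-benzyloxy-3-methoxybenzyl)-3,4,6-trimethoxybenzaldehyde
Conditions: MnO2 (activated), CH2Cl2, rt, subdued light
Reagents that add atoms: none
Why: MnO2 oxidation of a benzylic alcohol stops at the aldehyde and leaves the diarylmethane CH2 alone.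

Step 6
Reactants: 4 4-benzyloxy-3-methoxybenzaldehyde; 11 1-propynylmagnesium bromide
Product: 12 1-(4-benzyloxy-3-methoxyphenyl)but-2-yn-1-ol (racemic)
Conditions: THF, 0 °C; aq NH4Cl
Reagents that add atoms: none
Why: Grignard 1,2-addition of an alkynylmagnesium halide to an aromatic aldehyde; the racemic carbinol centre is removed in step 7.

Step 7
Reactants: 12 1-(4-benzyloxy-3-methoxyphenyl)but-2-yn-1-ol
Product: 13 1-(4-benzyloxy-3-methoxyphenyl)but-2-yn-1-one
Conditions: MnO2 (activated), CH2Cl2, rt
Reagents that add atoms: none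
Why: MnO2 oxidation of an alcohol that is both benzylic and propargylic should give the conjugated ynone cleanly.

Step 8
Reactants: 10 2-(4-benzyloxy-3-methoxybenzyl)-3,4,6-trimethoxybenzaldehyde; 13 1-(4-benzyloxy-3-methoxyphenyl)but-2-yn-1-one
Product: 16 6-(4-benzyloxy-3-methoxybenzoyl)-8-(4-benzyloxy-3-methoxyphenyl)-1,2,4-trimethoxy-7-methylnaphthalene, via hydroxy-ortho-quinodimethane 14 (not isolated), via dihydronaphthol adduct 15 (not isolated)
Conditions: hν (365 nm), 13 (3 equiv), degassed PhMe, rt; lamp off; TsOH·H2O (cat.), 50 °C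
Reagents that add atoms: none
Why: Photoenolisation/Diels–Alder reaction: excitation of the aldehyde and 1,5-hydrogen transfer from the doubly benzylic CH2 (the carbonyl oxygen is turned toward it, away from the flanking OMe) give the hydroxy-ortho-quinodimethane 14 with OH and aryl outward, the long-lived photoenol isomer. Ring B is closed by an intermolecular, thermal, suprafacial [4+2] cycloaddition of this diene with the ynone, which forms C5–C6 and C7–C8 together and restores the aromaticity of ring A, as in the known trapping of photoenols of ortho-alkyl- and ortho-benzylbenzaldehydes by acetylenic ketones and esters. The orientation needed (acyl carbon to C5, methyl carbon to C8) should follow from the enol oxygen, which puts the largest HOMO coefficient on the remote terminus C8 so that it pairs with the β-carbon of the ynone, and from a hydrogen bond between the enol OH and the ynone carbonyl that holds the acyl group on the C5 side. The two stereocentres of adduct 15 (C5 and C8, cis from the out,out-diene, racemic) have no consequence, because acid removes OH from C5 and H from C8 in a 1,4-elimination driven by formation of the naphthalene. Acid is added only after the lamp is off, so that the ortho-methyl diaryl ketone 16, itself a photoenol precursor, is not irradiated.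

Step 9
Reactants: 16 6-(4-benzyloxy-3-methoxybenzoyl)-8-(4-benzyloxy-3-methoxyphenyl)-1,2,4-trimethoxy-7-methylnaphthalene
Product: 17 6-(4-benzyloxy-3-methoxybenzyl)-8-(4-benzyloxy-3-methoxyphenyl)-1,2,4-trimethoxy-7-methylnaphthalene
Conditions: Et3SiH, CF3CO2H, CH2Cl2, 0 °C → rt
Reagents that add atoms: none
Why: Ionic hydrogenation: the protonated diaryl ketone accepts hydride from the silane, the carbinol ionises to a cation stabilised by the 4-alkoxyphenyl ring and is reduced again to CH2, while aryl benzyl and methyl ethers tolerate dilute CF3CO2H at this temperature.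

Step 10
Reactants: 17 6-(4-benzyloxy-3-methoxybenzyl)-8-(4-benzyloxy-3-methoxyphenyl)-1,2,4-trimethoxy-7-methylnaphthalene
Product: 18 6-(4-benzyloxy-3-methoxybenzyl)-8-(4-benzyloxy-3-methoxyphenyl)-2-methoxy-7-methyl-1,4-naphthoquinone
Conditions: (NH4)2Ce(NO3)6, MeCN/H2O, 0 °C
Reagents that add atoms: water, O
Why: Oxidative demethylation of a para-dimethoxyarene by tetravalent cerium: two one-electron oxidations with attack of water at C1 and C4 expel two methanol molecules and give the para-quinone with the C2 methoxy retained; the trimethoxynaphthalene is much more easily oxidised than the benzyloxy-methoxyphenyl rings.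

Step 11
Reactants: 18 6-(4-benzyloxy-3-methoxybenzyl)-8-(4-benzyloxy-3-methoxyphenyl)-2-methoxy-7-methyl-1,4-naphthoquinone
Product: 20 larreantin, via hydroquinone 19 (not isolated)
Conditions: H2 (1 atm), 10% Pd/C, EtOAc, rt; filter; air, rt
Reagents that add atoms: none
Why: Catalytic hydrogenolysis cleaves both aryl benzyl ethers; the quinone is reduced to the naphthohydroquinone at the same time and this electron-rich hydroquinone should autoxidise back to the quinone in air on work-up.

**Compound list**

1 | 2,4,5-trimethoxybenzoic acid | COc1cc(OC)c(C(=O)O)cc1OC | starting material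
2 | 2,4,5-trimethoxybenzoyl chloride | COc1cc(OC)c(C(=O)Cl)cc1OC | intermediate
3 | N,N-diethyl-2,4,5-trimethoxybenzamide | CCN(CC)C(=O)c1cc(OC)c(OC)cc1OC | intermediate
4 | 4-benzyloxy-3-methoxybenzaldehyde (O-benzylvanillin) | COc1cc(C=O)ccc1OCc1ccccc1 | starting material
5 | N,N-diethyl-2-lithio-3,4,6-trimethoxybenzamide | CCN(CC)C(=O)c1c([Li])c(OC)c(OC)cc1OC | intermediate
6 | N,N-diethyl-2-[(4-benzyloxy-3-methoxyphenyl)(hydroxy)methyl]-3,4,6-trimethoxybenzamide (racemic) | CCN(CC)C(=O)c1c(C(O)c2ccc(OCc3ccccc3)c(OC)c2)c(OC)c(OC)cc1OC | intermediate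
7 | 3-(4-benzyloxy-3-methoxyphenyl)-4,5,7-trimethoxyisobenzofuran-1(3H)-one (racemic) | COc1cc(OC)c2c(c1OC)C(c1ccc(OCc3ccccc3)c(OC)c1)OC2=O | intermediate
8 | 2-(4-benzyloxy-3-methoxybenzyl)-3,4,6-trimethoxybenzoic acid | COc1cc(OC)c(C(=O)O)c(Cc2ccc(OCc3ccccc3)c(OC)c2)c1OC | intermediate
9 | [2-(4-benzyloxy-3-methoxybenzyl)-3,4,6-trimethoxyphenyl]methanol | COc1cc(OC)c(CO)c(Cc2ccc(OCc3ccccc3)c(OC)c2)c1OC | intermediate
10 | 2-(4-benzyloxy-3-methoxybenzyl)-3,4,6-trimethoxybenzaldehyde | COc1cc(OC)c(C=O)c(Cc2ccc(OCc3ccccc3)c(OC)c2)c1OC | intermediate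
11 | 1-propynylmagnesium bromide | CC#C[Mg]Br | starting material
12 | 1-(4-benzyloxy-3-methoxyphenyl)but-2-yn-1-ol (racemic) | CC#CC(O)c1ccc(OCc2ccccc2)c(OC)c1 | intermediate
13 | 1-(4-benzyloxy-3-methoxyphenyl)but-2-yn-1-one | CC#CC(=O)c1ccc(OCc2ccccc2)c(OC)c1 | intermediate
14 | 6-[(4-benzyloxy-3-methoxyphenyl)methylidene]-5-(hydroxymethylidene)-1,2,4-trimethoxycyclohexa-1,3-diene (photoenol of 10, OH and aryl both outward) | O/C=C1/C(=C/c2ccc(OCc3ccccc3)c(OC)c2)C(OC)=C(OC)C=C1OC | intermediate
15 | 6-(4-benzyloxy-3-methoxybenzoyl)-8-(4-benzyloxy-3-methoxyphenyl)-1,2,4-trimethoxy-7-methyl-5,8-dihydronaphthalen-5-ol (5,8-cis, racemic, one enantiomer drawn) | O[C@@H]1C(C(=O)c3ccc(OCc4ccccc4)c(OC)c3)=C(C)[C@H](c3ccc(OCc4ccccc4)c(OC)c3)c2c(OC)c(OC)cc(OC)c21 | intermediate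
16 | 6-(4-benzyloxy-3-methoxybenzoyl)-8-(4-benzyloxy-3-methoxyphenyl)-1,2,4-trimethoxy-7-methylnaphthalene | COc1cc(OC)c2cc(C(=O)c3ccc(OCc4ccccc4)c(OC)c3)c(C)c(-c3ccc(OCc4ccccc4)c(OC)c3)c2c1OC | intermediate
17 | 6-(4-benzyloxy-3-methoxybenzyl)-8-(4-benzyloxy-3-methoxyphenyl)-1,2,4-trimethoxy-7-methylnaphthalene | COc1cc(OC)c2cc(Cc3ccc(OCc4ccccc4)c(OC)c3)c(C)c(-c3ccc(OCc4ccccc4)c(OC)c3)c2c1OC | intermediate
18 | 6-(4-benzyloxy-3-methoxybenzyl)-8-(4-benzyloxy-3-methoxyphenyl)-2-methoxy-7-methyl-1,4-naphthoquinone | COC1=CC(=O)c2cc(Cc3ccc(OCc4ccccc4)c(OC)c3)c(C)c(-c3ccc(OCc4ccccc4)c(OC)c3)c2C1=O | intermediate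
19 | 6-(4-hydroxy-3-methoxybenzyl)-8-(4-hydroxy-3-methoxyphenyl)-2-methoxy-7-methylnaphthalene-1,4-diol | COc1cc(O)c2cc(Cc3ccc(O)c(OC)c3)c(C)c(-c3ccc(O)c(OC)c3)c2c1O | intermediate
20 | larreantin, 6-(4-hydroxy-3-methoxybenzyl)-8-(4-hydroxy-3-methoxyphenyl)-2-methoxy-7-methyl-1,4-naphthoquinone | COC1=CC(=O)c2cc(Cc3ccc(O)c(OC)c3)c(C)c(-c3ccc(O)c(OC)c3)c2C1=O | target

**Step count and risks**

Total step count: 11. Longest linear sequence: 9 steps (steps 1–5 and 8–11); the ynone branch (steps 6–7) joins at step 8.

Steps most likely to fail: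

1. Step 8 (key step). The photoenol may revert to 10 faster than the β-methyl ynone captures it. The ynone and the adduct also absorb light and may be consumed in side reactions. Fallback, setting out from 10: irradiation (365 nm) in benzene saturated with SO2 should trap the photoenol 14 as cis-3-(4-benzyloxy-3-methoxyphenyl)-1-hydroxy-4,5,7-trimethoxy-1,3-dihydrobenzo[c]thiophene 2,2-dioxide F1, a known way of storing such dienols. F1 is then heated in the dark with 13 (3 equiv) and ZnO in PhMe at about 90 °C. Cheletropic loss of SO2 regenerates 14 thermally in a concentrated solution of the ynone, with no light reaching 13, 15 or the product. Acid treatment as in step 8 then dehydrates 15 and the sequence comes back at 16.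

2. Step 10. Oxidation may take the ortho path, with loss of the C1 and C2 methyl groups, so that part of the material ends as the 1,2-quinone. Fallback, setting out from 17: the crude oxidation mixture, which may hold 6-(4-benzyloxy-3-methoxybenzyl)-8-(4-benzyloxy-3-methoxyphenyl)-4-methoxy-7-methyl-1,2-naphthoquinone F2 beside 18, is stirred with dilute aqueous NaOH in THF and then acidified. Both vinylogous esters should hydrolyse to the same compound, 6-(4-benzyloxy-3-methoxybenzyl)-8-(4-benzyloxy-3-methoxyphenyl)-2-hydroxy-7-methyl-1,4-naphthoquinone F3, because their hydrolysis products are tautomers. HCl in MeOH then methylates this vinylogous acid at the C2 oxygen under thermodynamic control, and the sequence comes back at 18.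

3. Step 9. Acid may protonate the electron-rich trimethoxynaphthalene and open a path to ring reduction, or loosen the benzyl ethers before the hindered ketone is fully reduced. Fallback, setting out from 16: the order of oxidation and deoxygenation is inverted. (NH4)2Ce(NO3)6 in aqueous MeCN first converts the acid-sensitive ring A into the quinone, giving 6-(4-benzyloxy-3-methoxybenzoyl)-8-(4-benzyloxy-3-methoxyphenyl)-2-methoxy-7-methyl-1,4-naphthoquinone F4. Ionic hydrogenation (Et3SiH, CF3CO2H, CH2Cl2) is then run on F4, whose ring A no longer protonates, while the 4-alkoxyphenyl ring still stabilises the benzylic cation. Any hydroquinone formed by the silane is returned to the quinone by air on work-up, and the sequence comes back at 18.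

**Further compounds**

F1 | step 8 | cis-3-(4-benzyloxy-3-methoxyphenyl)-1-hydroxy-4,5,7-trimethoxy-1,3-dihydrobenzo[c]thiophene 2,2-dioxide (racemic, one enantiomer drawn) | O[C@H]1c2c(OC)cc(OC)c(OC)c2[C@@H](c2ccc(OCc3ccccc3)c(OC)c2)S1(=O)=O
F2 | step 10 | 6-(4-benzyloxy-3-methoxybenzyl)-8-(4-benzyloxy-3-methoxyphenyl)-4-methoxy-7-methyl-1,2-naphthoquinone | COC1=CC(=O)C(=O)c2c(-c3ccc(OCc4ccccc4)c(OC)c3)c(C)c(Cc3ccc(OCc4ccccc4)c(OC)c3)cc12
F3 | step 10 | 6-(4-benzyloxy-3-methoxybenzyl)-8-(4-benzyloxy-3-methoxyphenyl)-2-hydroxy-7-methyl-1,4-naphthoquinone | OC1=CC(=O)c2cc(Cc3ccc(OCc4ccccc4)c(OC)c3)c(C)c(-c3ccc(OCc4ccccc4)c(OC)c3)c2C1=O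
F4 | step 9 | 6-(4-benzyloxy-3-methoxybenzoyl)-8-(4-benzyloxy-3-methoxyphenyl)-2-methoxy-7-methyl-1,4-naphthoquinone | COC1=CC(=O)c2cc(C(=O)c3ccc(OCc4ccccc4)c(OC)c3)c(C)c(-c3ccc(OCc4ccccc4)c(OC)c3)c2C1=O
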